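(The constants are those of an exercise; the result is computed.)

Divide the rate at which step 2 uses mono adduct by the rate at which step 1 uses substrate, and time drops out of these flasks.

common to all: substrate 5.0 × 10⁻⁴ M; time 6.0 s
- Thursday's: partner 0.300 mM
- Friday's: partner 0.600 mM
- Monday's: partner 1.20 mM
- Sunday's: partner 2.50 mM

    substrate + partner → mono adduct (k1 = 630 M⁻¹ s⁻¹)
    partner + mono adduct → double product (k2 = 300 M⁻¹ s⁻¹)
    partner + double product → tris adduct (k3 = 190 M⁻¹ s⁻¹)
    partner + tris adduct → tetra adduct (k4 = 1400 M⁻¹ s⁻¹)
    substrate + mono adduct → side product (k5 = 69 M⁻¹ s⁻¹)

* amount of mono adduct at the end, in percent of the substrate charged for Thursday's, Friday's, Monday's, Sunday's, in this order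
* how the row runs (hardly changes / falls all the way / falls, then rises / rises all the way / rises, then falls)

- a species is counted by the substrate in it: one side product counts as two
- "hardly changes" means that all values lie within two and a half points (for a concentration: within two and a half percent of the largest)
- run time (Thursday's): 6.0 s

1. Let s and m be substrate and mono adduct as fractions of the substrate charge. Partner stands in both rates and cancels with the clock, which leaves κ = 0.476, the selectivity factor: how readily partner takes mono adduct against substrate.

2. Step 5 is set aside here as a simplification, though it also takes mono adduct: on Thursday's charges the half-life of mono adduct by step 5 alone, 20 s, is longer than the run's 6.0 s. Then m follows s along one curve: m = (s^κ − s)/(1 − κ).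

3. The curve tops at s = 24.3%, where m = 50.9%. On this curve m rises as s falls towards that top, and m falls as s goes below it.

4. First link: partner held at its charge gives Thursday's s = 32.2%. But Thursday's partner charge is smaller than the substrate charge, and with step 5 set aside Thursday's substrate stops no lower than 40.0%, so this link breaks.

5. Reforged link: step 1 spends one partner per substrate lost, and partner taken by the later steps is not counted in this estimate. With β the partner charge per substrate charge, and E = exp(k1 × (substrate charge − partner charge) × time), s = (1 − β)E/(E − β). The four flasks give s = 55.7%, 26.6%, 4.26% and 0.0417%.

6. The curve turns these into a committed row of 38.1%, 50.8%, 34.4% and 4.62%. Friday's s stands above the top and Monday's below it, so the row rises, then falls.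

7. The forecast, reckoned by “partner exposure”, differs in its numbers: 33%, 46%, 39%, 11%, and rises, then falls.

8. The flasks give 33.3%, 46.3%, 39.8%, 10.8%: rises, then falls.

Sunday's end substrate, 0.27%, set on the curve with κ = 0.476, gives 10.9%, and Monday's, 7.23%, gives 40.9% against 39.8%. Sunday's substrate stood higher than 0.0417%. On Sunday's, the falling level of partner and the time allowed act together to leave mono adduct at 10.8%: with partner held at its charge the end value is 2.06%, and at 60.0 s it is 0%.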